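The data come from a simulation with made-up constants.

A chain is counted once however long it grows, so the average length is monomer in chains divided by chains begun.

the same everywhere: free monomer 0.50 M

| run | initiator | remark | time |
|---|---|---|---|
| spring | 0.76 mol% | run made earlier |  |
| dawn | 0.98 mol% | run made earlier |  |
| midnight | 1.3 mol% | run made earlier |  |
| north-east | 1.8 mol% |  | 5.0 h |
| south-west | 0.6 mol% |  | 5.0 h |

| run | time / h | monomer in chains / % |
|---|---|---|
| spring | 0.200 | 4 |
| spring | 0.500 | 10 |
| spring | 1.00 | 23 |
| spring | 2.50 | 42 |
| dawn | 0.667 | 16 |
| dawn | 1.33 | 31 |
| dawn | 2.00 | 41 |
| dawn | 2.50 | 49 |
| midnight | 0.200 | 8 |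
| midnight | 0.500 | 16 |
| midnight | 1.00 | 28 |
| midnight | 2.50 | 53 |

(standard deviation of a reading: 1.5 percentage points)

- the average divides the monomer in chains by the number of chains begun, living and dead together
- the earlier runs do not show the number of chains; that part of a forecast is a guess

1. which of the two ends with the longer chains by the average number of monomer units in a chain (chains begun, living or dead) ("neither" if they lie within 10 %) (north-east / south-west / neither)
2. average number of monomer units in a chain (chains begun, living or dead) at the end, north-east
3. average number of monomer units in a chain (chains begun, living or dead) at the end, south-west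

For a pseudo-first-order loss of free monomer, integration gives the conversion x = 1 − exp(−kt), with rate constant k. I read k from the last readings: 0.302 h⁻¹ in the midnight run and 0.218 h⁻¹ in the spring run. I scale these by the square root of the loading, so I estimate k = 0.355 h⁻¹ and x = 83.1 % for north-east, and k = 0.194 h⁻¹ and x = 62.0 % for south-west.

The runs do not show chains, so I assume that one initiator begins one chain at most. This gives the chain ceiling C, the concentration of initiator charged: 0.00900 M in north-east and 0.00300 M in south-west. Dividing my estimate of reacted monomer by C gives estimated floors of 46.2 for north-east and 103 for south-west. I have no ceiling for the lengths, but I can bracket their ratio, south-west over north-east, between two assumptions. If chains follow loading it is 2.24, and if they follow k it is 1.37. Even the lower end of this bracket exceeds the 10 % margin, so I commit to south-west.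

The forecast also says south-west, with 60 (range 30 to 200) for north-east and 140 (range 70 to 450) for south-west, both above my floors. It states, “The ratio of about 2.3 is firm”, and its two lengths give 2.33, slightly above the upper end of my bracket.

The flask gives south-west, with 121 monomer units against 70.2 in north-east, a ratio of 1.72.

    free monomer + initiator → living end + monomer in chains (k = 0.0150 L mol⁻¹ s⁻¹)
    free monomer + living end → monomer in chains + living end, rate k2*[living end]*[free monomer] (k = 0.0340 L mol⁻¹ s⁻¹)
    monomer in chains + living end → free monomer + living end, rate k3*[living end] as long as [monomer in chains] is above zero (k = 0.00440 s⁻¹)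
    2 initiator → spent initiator (k = 0.790 L mol⁻¹ s⁻¹)

North-east holds 0.00504 M of living end at the asked time, which is 56.0 % of its ceiling C. A neighbour flask, north-east's recipe with 0.20 M of free monomer at the same loading, has a ceiling of 0.00360 M. It holds 0.00202 M of living end, again 56.0 %, and its chains average 25.0 monomer units.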